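**Assumption:** the lactol (hemiacylal) carbon is the only stereocentre and is (S) in the given SMILES. Free 3-hydroxyphthalides epimerise by ring–chain tautomerism in base or protic media, so the centre is carried as a configurationally stable chiral acetal, fixed by crystallisation-driven epimerisation, unveiled in the last step under neutral aprotic conditions, and the product is kept as a solid.

## Retrosynthetic overview

1. Target ⇐ depsidone whose (S)-lactol is masked as a photolabile 1-(2-nitrophenyl)ethyl acetal; the last step cleaves only the auxiliary C–O bond.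
2. Central seven-membered ring ⇐ fully functionalised para-depside, by late dehydrogenative phenol C–O coupling (ring-A 2-OH onto the ring-B C–H para to its free OH), as in the depside → depsidone oxidation.
3. Depside ⇐ haematommic acid (ring A) + the non-chelated 5-OH of a ring-B hydroxyphthalide acetal.
4. Ring-B lactol ring ⇐ oxidation of the methyl ortho to the carboxyl to aldehyde level with spontaneous ring closure; the acetal centre is funnelled to (3S) by acid-mediated epimerisation with crystallisation; CH2OAc ⇐ the formyl group.
5. Both rings ⇐ methyl haematommate ⇐ methyl orsellinate. Ring order: lactol (phthalide) ring first, central depsidone ring second.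

Phthalide numbering used below: 2-benzofuran-1(3H)-one, C1 = lactone C=O, C3 = acetal/lactol carbon.

## Route

**Step 1**
Reactants: 1 methyl orsellinate (methyl 2,4-dihydroxy-6-methylbenzoate)
Product: 2 methyl haematommate (methyl 3-formyl-2,4-dihydroxy-6-methylbenzoate)
Conditions: Cl2CHOMe, TiCl4, CH2Cl2, −10 → 0 °C; then aq. HCl; crystallise
Reagents that add atoms: dichloromethyl methyl ether, COC(Cl)Cl; water, O
Why: Rieche formylation, in which titanium phenoxide chelation directs the electrophile to C3 between the two hydroxyls, giving the doubly hydrogen-bonded aldehyde that is easily purified.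

**Step 2**
Reactants: 2 methyl haematommate
Product: 3 haematommic acid (3-formyl-2,4-dihydroxy-6-methylbenzoic acid)
Conditions: conc. H2SO4, 20 °C; then ice/H2O
Reagents that add atoms: water, O
Why: A_AC1 ester hydrolysis through the acylium ion of an electron-rich 2,6-disubstituted benzoate, which avoids the decarboxylation that alkaline hydrolysis of resorcylates causes.

**Step 3**
Reactants: 2 methyl haematommate
Product: 5 methyl 2,4-diacetoxy-3-(acetoxymethyl)-6-methylbenzoate, via salicyl alcohol triol 4 (not isolated)
Conditions: NaBH4, THF/H2O (20:1), 0 °C; then Ac2O, pyridine, cat. DMAP, 0 °C → rt (one pot)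
Reagents that add atoms: acetic anhydride, CC(=O)OC(C)=O
Why: Borohydride reduces the chelated aryl aldehyde but not the hindered salicylate ester, and exhaustive O-acetylation in the same flask traps the quinone-methide-prone 2,6-dihydroxybenzyl alcohol as a robust triacetate.

**Step 4**
Reactants: 5 methyl 2,4-diacetoxy-3-(acetoxymethyl)-6-methylbenzoate; 6 chiral 1-(2-nitrophenyl)ethanol (enantiomer chosen so that the (3S) acetal crystallises)
Product: 10 (3S)-5,7-diacetoxy-6-(acetoxymethyl)-3-[1-(2-nitrophenyl)ethoxy]phthalide, via gem-dibromide 7 (not isolated), via 3-bromophthalide 8 (not isolated), via (3R)-acetal epimer 9 (not isolated)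
Conditions: NBS (2.2 equiv), cat. AIBN, PhCl, 85 °C; then 132 °C (−MeBr); cool, filter; 6 (1.05 equiv), 2,6-lutidine, 50 °C; aq. wash, solvent swap; CSA (5 mol%), iPr2O/heptane slurry, 40 → 5 °C, seeded with 10; filter
Reagents that add atoms: N-bromosuccinimide, O=C1CCC(=O)N1Br (its bromine is carried only in 7 and 8; the atoms added to 10 come from reactant 6)
Why: Wohl–Ziegler dibromination occurs at the only unhindered non-oxygenated benzylic position, the ortho ester closes onto the gem-dibromide with loss of MeBr to form the lactol ring as its bromide, SN1 substitution through the phthalidyl oxocarbenium gives both C3 epimers (about 1:1), and a crystallisation-induced diastereomer transformation then sets the (3S) centre, because catalytic acid interconverts epimer 9 and 10 through the same oxocarbenium while the less soluble (3S) acetal 10 crystallises out under control of the auxiliary, whose nitro-deactivated benzylic centre does not ionise.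

**Step 5**
Reactants: 10 (3S)-5,7-diacetoxy-6-(acetoxymethyl)-3-[1-(2-nitrophenyl)ethoxy]phthalide
Product: 11 (3S)-6-(acetoxymethyl)-5,7-dihydroxy-3-[1-(2-nitrophenyl)ethoxy]phthalide
Conditions: NH3 (7 M in MeOH, 4.5 equiv), THF, −20 → 0 °C; then AcOH
Reagents that add atoms: none
Why: Chemoselective aminolysis, because the two aryl acetates (phenoxide leaving groups activated by the lactone carbonyl) react far faster than the primary alkyl acetate or the lactone, and the resulting carbonyl-conjugated phenoxides are poor quinone-methide precursors at this temperature, so CH2OAc and the acetal centre are untouched.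

**Step 6**
Reactants: 11 (3S)-6-(acetoxymethyl)-5,7-dihydroxy-3-[1-(2-nitrophenyl)ethoxy]phthalide; 3 haematommic acid
Product: 12 (3S)-6-(acetoxymethyl)-7-hydroxy-3-[1-(2-nitrophenyl)ethoxy]-1-oxo-1,3-dihydro-2-benzofuran-5-yl 3-formyl-2,4-dihydroxy-6-methylbenzoate (para-depside)
Conditions: DCC, DMAP (5 mol%), CH2Cl2/THF, 0 °C → rt
Reagents that add atoms: none
Why: Steglich-type depside esterification, in which the free 5-OH of 11 is acylated in preference to the 7-OH hydrogen-bonded to the lactone carbonyl, while the chelated phenols of 3 do not self-acylate.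

**Step 7**
Reactants: 12 para-depside
Product: 13 galbinic acid (S)-lactol O-[1-(2-nitrophenyl)ethyl] ether (depsidone; ring-A 2-oxygen bonded to phthalide C4)
Conditions: PhI(OAc)2 (1.05 equiv), (CF3)2CHOH, 2 mM, −20 → 0 °C
Reagents that add atoms: none
Why: Proposed new method: PhI(OAc)2 exchanges a ligand at the ring-B 7-OH, the only weakly chelated phenol with a para C–H (the ring-A phenols sit in strong six-membered hydrogen bonds), the tethered ring-A 2-OH attacks the para carbon C4 through a seven-membered transition state with loss of PhI, and the 4-aryloxycyclohexadienone tautomerises to the aromatic depsidone, with non-nucleophilic HFIP, high dilution and one equivalent of oxidant limiting over-oxidation; the closest known reaction types are hypervalent-iodine para-oxygenation of phenols (dearomatisation–rearomatisation) and Tl(III)/I(III)-mediated intramolecular phenol C–O couplings to diaryl ethers, and no stereocentre is formed or touched.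

**Step 8**
Reactants: 13 depsidone acetal
Product: 14 galbinic acid, (S)-lactol (target)
Conditions: hν (365 nm, flow), degassed MeCN, 0 °C; concentrate below 10 °C; crystallise at once (acetone/heptane)
Reagents that add atoms: none
Why: o-Nitrobenzyl photocleavage (intramolecular H-abstraction, aci-nitro, hemiketal collapse) breaks only the auxiliary C–O bond, so the (S)-lactol set in step 4 is released with retention under neutral aprotic conditions, while the o-hydroxyaryl carbonyl chromophores of the depsidone dissipate light harmlessly by excited-state proton transfer.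

## Compound list

1 | methyl orsellinate | COC(=O)c1c(C)cc(O)cc1O | starting material
2 | methyl haematommate | COC(=O)c1c(C)cc(O)c(C=O)c1O | intermediate
3 | haematommic acid | Cc1cc(O)c(C=O)c(O)c1C(=O)O | intermediate
4 | methyl 2,4-dihydroxy-3-(hydroxymethyl)-6-methylbenzoate | COC(=O)c1c(C)cc(O)c(CO)c1O | intermediate (not isolated)
5 | methyl 2,4-diacetoxy-3-(acetoxymethyl)-6-methylbenzoate | COC(=O)c1c(C)cc(OC(C)=O)c(COC(C)=O)c1OC(C)=O | intermediate
6 | 1-(2-nitrophenyl)ethanol (one enantiomer; hand of this auxiliary not drawn here or in 9–13, F1 and F2) | CC(O)c1ccccc1[N+](=O)[O-] | starting material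
7 | methyl 2,4-diacetoxy-3-(acetoxymethyl)-6-(dibromomethyl)benzoate | COC(=O)c1c(C(Br)Br)cc(OC(C)=O)c(COC(C)=O)c1OC(C)=O | intermediate (not isolated)
8 | rac-5,7-diacetoxy-6-(acetoxymethyl)-3-bromophthalide | O=C1OC(Br)c2cc(OC(C)=O)c(COC(C)=O)c(OC(C)=O)c12 | intermediate (not isolated)
9 | (3R)-5,7-diacetoxy-6-(acetoxymethyl)-3-[1-(2-nitrophenyl)ethoxy]phthalide (C3 epimer of 10, epimerised in the flask) | O=C1O[C@@H](OC(C)c3ccccc3[N+](=O)[O-])c2cc(OC(C)=O)c(COC(C)=O)c(OC(C)=O)c12 | intermediate (not isolated)
10 | (3S)-5,7-diacetoxy-6-(acetoxymethyl)-3-[1-(2-nitrophenyl)ethoxy]phthalide | O=C1O[C@H](OC(C)c3ccccc3[N+](=O)[O-])c2cc(OC(C)=O)c(COC(C)=O)c(OC(C)=O)c12 | intermediate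
11 | (3S)-6-(acetoxymethyl)-5,7-dihydroxy-3-[1-(2-nitrophenyl)ethoxy]phthalide | O=C1O[C@H](OC(C)c3ccccc3[N+](=O)[O-])c2cc(O)c(COC(C)=O)c(O)c12 | intermediate
12 | para-depside: (3S)-6-(acetoxymethyl)-7-hydroxy-3-[1-(2-nitrophenyl)ethoxy]-1-oxo-1,3-dihydro-2-benzofuran-5-yl 3-formyl-2,4-dihydroxy-6-methylbenzoate | O=C1O[C@H](OC(C)c3ccccc3[N+](=O)[O-])c2cc(OC(=O)c4c(C)cc(O)c(C=O)c4O)c(COC(C)=O)c(O)c12 | intermediate
13 | galbinic acid (S)-lactol O-[1-(2-nitrophenyl)ethyl] ether | CC(=O)OCc1c(O)c2c(c3c1OC(=O)c1c(C)cc(O)c(C=O)c1O3)[C@@H](OC(C)c4ccccc4[N+](=O)[O-])OC2=O | intermediate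
14 | galbinic acid, (S)-lactol | CC(=O)OCc1c(O)c2c(c3c1OC(=O)c1c(C)cc(O)c(C=O)c1O3)[C@@H](O)OC2=O | target

## Step count and risks

Total steps: 8. Longest linear sequence: 7 (steps 1, 3, 4, 5, 6, 7, 8).

**Step 7 (dehydrogenative C–O coupling).** Ring A may be oxidised instead, acetate may add at the para carbon, or the p-aryloxyphenol product may over-oxidise. The fallback replaces C–H oxidation by a redox-neutral cross-coupling. It sets out from 11, which is brominated at its only free ring position (NBS, MeCN, −20 °C) to (3S)-6-(acetoxymethyl)-4-bromo-5,7-dihydroxy-3-[1-(2-nitrophenyl)ethoxy]phthalide F1. DCC esterification with 3 then gives the 4-bromo para-depside F2. Intramolecular Ullmann etherification (CuI, picolinic acid, K3PO4, dioxane, 80 °C) joins the ring-A 2-oxygen to C4 and returns to the route at 13.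

**Step 8 (photolytic unveiling and configurational integrity).** Light may be absorbed unproductively by the depsidone, or the freed lactol may partly epimerise through its own acidic phenols. The fallback obtains the enantiomer by resolution instead of stereoretentive deprotection. It sets out from 13, which is cleaved by acidolysis (TFA/CH2Cl2/H2O, 0 °C, auxiliary recovered) to racemic galbinic acid F3. This is resolved by cold, acid-modified preparative chiral SFC on an amylose phase, or by seeded crystallisation-induced deracemisation that uses the ring–chain tautomerism to funnel material into the (S) crystals, and the route is rejoined at 14.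

**Step 4 (double benzylic bromination, thermal lactonisation, acetal formation, epimer funnelling).** The risks are mixed bromination levels, sluggish loss of MeBr, poor capture by the hindered alcohol, and a slurry in which 10 fails to crystallise; seed crystals of 10 come from a small chromatographed batch. The fallback uses ionic oxidation, transacetalisation and chromatographic sorting of the epimers. It sets out from 5, which is monobrominated (NBS, 1.05 equiv) to methyl 2,4-diacetoxy-3-(acetoxymethyl)-6-(bromomethyl)benzoate F4. Kornblum-type oxidation with N-methylmorpholine N-oxide (MeCN, rt) gives methyl 2,4-diacetoxy-3-(acetoxymethyl)-6-formylbenzoate F5. Acid-catalysed pseudo-esterification with 6 (CSA, toluene, 4 Å sieves; hemiacetal closes onto the ester with loss of methanol) then gives the acetal as an equilibrium mixture of the (3R) epimer 9 and the (3S) epimer 10. These are separated on silica, the fraction of 9 is re-equilibrated with CSA and separated again, and the route is rejoined at 10.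

## Further compounds

F1 | step 7 | (3S)-6-(acetoxymethyl)-4-bromo-5,7-dihydroxy-3-[1-(2-nitrophenyl)ethoxy]phthalide | O=C1O[C@H](OC(C)c3ccccc3[N+](=O)[O-])c2c(Br)c(O)c(COC(C)=O)c(O)c12
F2 | step 7 | (3S)-6-(acetoxymethyl)-4-bromo-7-hydroxy-3-[1-(2-nitrophenyl)ethoxy]-1-oxo-1,3-dihydro-2-benzofuran-5-yl 3-formyl-2,4-dihydroxy-6-methylbenzoate | O=C1O[C@H](OC(C)c3ccccc3[N+](=O)[O-])c2c(Br)c(OC(=O)c4c(C)cc(O)c(C=O)c4O)c(COC(C)=O)c(O)c12
F3 | step 8 | racemic galbinic acid (both lactol configurations) | CC(=O)OCc1c(O)c2c(c3c1OC(=O)c1c(C)cc(O)c(C=O)c1O3)C(O)OC2=O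
F4 | step 4 | methyl 2,4-diacetoxy-3-(acetoxymethyl)-6-(bromomethyl)benzoate | COC(=O)c1c(CBr)cc(OC(C)=O)c(COC(C)=O)c1OC(C)=O
F5 | step 4 | methyl 2,4-diacetoxy-3-(acetoxymethyl)-6-formylbenzoate | COC(=O)c1c(C=O)cc(OC(C)=O)c(COC(C)=O)c1OC(C)=O
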